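The 20-membered ring contains ring A (5-hydroxy-1,3-phenylene), the ether oxygen, ring B (2,6-dihydroxy-1,4-phenylene) and a saturated chain C1–C12 from ring B to ring A. Everything rests on disconnecting the unactivated C4–C5 methylene–methylene bond, read as a masked olefin. Ring-closing metathesis of an open diaryl ether with a pent-4-enyl arm on ring B and a non-8-enyl arm on ring A closes the macrocycle at C4=C5; hydrogenation in the same flask saturates it. The step exploits the bent aryl–O–aryl hinge and the absence of any functional group along C1–C12. Methyl ethers mask the three phenols until the end.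

Key step: step 4

Remark: the target has no stereocentre; the metathesis olefin 10 is expected as an E/Z mixture and is written without geometry, because the hydrogenation that follows removes it.

Step 1
Reactants: 1 1,3-dibromo-5-methoxybenzene; 2 9-bromonon-1-ene
Product: 4 1-bromo-3-methoxy-5-(non-8-en-1-yl)benzene, via arylmagnesium chloride 3 (not isolated)
Conditions: iPrMgCl·LiCl (1.05 equiv), THF, −15 °C to rt; then 2, Li2CuCl4 (5 mol%), THF/NMP, 0 °C to rt
Reagents that add atoms: none
Why: A single bromine–magnesium exchange (the arylmagnesium formed deactivates the second bromide) followed by a Kochi-type copper-catalysed sp2–sp3 coupling with the primary alkyl bromide should install the nonenyl arm and keep one aryl bromide for the ether coupling, the secondary 2-bromopropane by-product being a much poorer electrophile under copper catalysis.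

Step 2
Reactants: 5 4-allyl-2,6-dimethoxyphenol; 6 vinyl bromide
Product: 8 2,6-dimethoxy-4-(pent-4-en-1-yl)phenol, via bis-boryl adduct 7 (not isolated)
Conditions: 9-BBN (2.2 equiv), THF, 0 °C to rt; then 6 (1 M in THF), Pd(dppf)Cl2 (5 mol%), aq. K3PO4, THF/DMF, rt to 50 °C, sealed tube
Reagents that add atoms: none
Why: Anti-Markovnikov hydroboration of the allyl group with 9-BBN and a B-alkyl Suzuki–Miyaura coupling of the primary alkylborane with vinyl bromide should lengthen the allyl group by two carbons to the pent-4-enyl arm, the phenol consuming one equivalent of borane as an aryloxyborane that the aqueous base hydrolyses again.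

Step 3
Reactants: 4 1-bromo-3-methoxy-5-(non-8-en-1-yl)benzene; 8 2,6-dimethoxy-4-(pent-4-en-1-yl)phenol
Product: 9 1,3-dimethoxy-2-[3-methoxy-5-(non-8-en-1-yl)phenoxy]-5-(pent-4-en-1-yl)benzene
Conditions: CuI (10 mol%), picolinic acid (20 mol%), K3PO4, DMSO, 90 °C
Reagents that add atoms: none
Why: The Ullmann-type copper-catalysed C–O coupling with picolinic acid as ligand is established for doubly ortho-substituted phenols and electron-rich aryl bromides, and the isolated terminal olefins and methyl ethers are inert to copper and phosphate.

Step 4
Reactants: 9 1,3-dimethoxy-2-[3-methoxy-5-(non-8-en-1-yl)phenoxy]-5-(pent-4-en-1-yl)benzene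
Product: 11 tri-O-methyl ether of the target macrocycle, via macrocyclic alkene 10 (not isolated)
Conditions: second-generation Grubbs catalyst (5 mol%), CH2Cl2 (2 mM), 40 °C, argon sparge; concentrate; then H2 (1 atm), Pd/C, EtOAc, rt
Reagents that add atoms: none
Why: The ruthenium alkylidene loads onto one terminal olefin and an intramolecular [2+2] cycloaddition/cycloreversion through a ruthenacyclobutane with the second olefin expels ethene and forms the C4=C5 double bond, which the palladium-catalysed hydrogenation of the crude mixture converts into the C4–C5 single bond. The closest known reaction type is macrocyclic ring-closing metathesis followed by hydrogenation, as practised for cyclophanes and macrolides. The only ring closed is the 20-membered meta,para-cyclophane ring, closed end to end between two unhindered monosubstituted olefins that the aryl–O–aryl hinge turns toward each other. No stereocentre is created, and the E/Z ratio of 10 is erased by the hydrogenation. The selectivity needed is ring closure over intermolecular diene metathesis, secured by high dilution, by removal of ethene and by the reversibility of metathesis, which lets oligomers back-bite to the strain-free macrocycle. Both olefins lie three and seven methylenes away from the arenes and from every oxygen, so no unproductive chelate or styrene-type alkylidene is expected.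

Step 5
Reactants: 11 tri-O-methyl ether of the target macrocycle
Product: 12 target macrocycle (ring A 3-hydroxyphenyl, ring B 2,6-dihydroxyphenyl, joined by the ether oxygen and by a (CH2)12 chain from ring B C4 to ring A C5)
Conditions: BBr3 (6 equiv), CH2Cl2, −78 °C to rt; then H2O
Reagents that add atoms: none
Why: BBr3 demethylation of aryl methyl ethers proceeds by Lewis acid coordination and bromide attack at the methyl carbon, whereas the diaryl ether bond and the saturated chain are inert, so aqueous work-up should release all three phenols.

Compound list
1 | 1,3-dibromo-5-methoxybenzene | COc1cc(Br)cc(Br)c1 | starting material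
2 | 9-bromonon-1-ene | C=CCCCCCCCBr | starting material
3 | (3-bromo-5-methoxyphenyl)magnesium chloride (LiCl complex) | COc1cc(Br)cc([Mg]Cl)c1 | intermediate
4 | 1-bromo-3-methoxy-5-(non-8-en-1-yl)benzene | COc1cc(Br)cc(CCCCCCCC=C)c1 | intermediate
5 | 4-allyl-2,6-dimethoxyphenol | COc1cc(CC=C)cc(OC)c1O | starting material
6 | vinyl bromide (bromoethene) | C=CBr | starting material
7 | 9-{3-[4-(9-borabicyclo[3.3.1]nonan-9-yloxy)-3,5-dimethoxyphenyl]propyl}-9-borabicyclo[3.3.1]nonane | COc1cc(CCCB2C3CCCC2CCC3)cc(OC)c1OB1C2CCCC1CCC2 | intermediate
8 | 2,6-dimethoxy-4-(pent-4-en-1-yl)phenol | COc1cc(CCCC=C)cc(OC)c1O | intermediate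
9 | 1,3-dimethoxy-2-[3-methoxy-5-(non-8-en-1-yl)phenoxy]-5-(pent-4-en-1-yl)benzene | COc1cc(CCCCCCCC=C)cc(Oc2c(OC)cc(CCCC=C)cc2OC)c1 | intermediate
10 | macrocyclic alkene: tri-O-methyl ether of the target with a C4=C5 double bond in the chain (E/Z mixture, geometry not specified) | COc1cc2cc(c1)Oc1c(OC)cc(cc1OC)CCCC=CCCCCCCC2 | intermediate
11 | tri-O-methyl ether of the target macrocycle (saturated (CH2)12 chain) | COc1cc2cc(c1)Oc1c(OC)cc(cc1OC)CCCCCCCCCCCC2 | intermediate
12 | target macrocycle: 3-hydroxyphenyl (ring A) 2,6-dihydroxyphenyl (ring B) ether with ring B C4 and ring A C5 bridged by (CH2)12 | Oc1cc2cc(c1)Oc1c(O)cc(cc1O)CCCCCCCCCCCC2 | target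

Total step count: 5. Longest linear sequence: 4 steps (step 1 or step 2, then steps 3, 4 and 5).

Steps most likely to fail

Step 4. Intermolecular metathesis may outrun ring closure and give oligomers, or olefin migration before closure may lead to ring-contracted homologues. The fallback sets out from 9 and comes back at 11. Both terminal olefins of 9 would be cleaved by Lemieux–Johnson oxidation (OsO4 cat., NaIO4, 2,6-lutidine, dioxane/H2O) to the dialdehyde 8-{3-[2,6-dimethoxy-4-(4-oxobutyl)phenoxy]-5-methoxyphenyl}octanal F1. An intramolecular McMurry coupling (TiCl3, Zn–Cu couple, DME, reflux, syringe-pump addition) on the low-valent titanium surface should then join the two carbonyl carbons to the same C4=C5 olefin 10, this time isolated. Hydrogenation (H2, Pd/C, EtOAc) gives 11.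

Step 3. C–O bond formation at the doubly ortho-substituted phenoxide may be slow, so that reductive loss of bromine from the aryl bromide or oxidative degradation of the electron-rich phenoxide takes over. The fallback sets out from 4 and comes back at 9. Bromine–lithium exchange (n-BuLi, THF, −78 °C), trapping with B(OiPr)3 and acidic work-up would give [3-methoxy-5-(non-8-en-1-yl)phenyl]boronic acid F2. A Chan–Lam–Evans coupling of F2 with phenol 8 (Cu(OAc)2, pyridine, 4 Å molecular sieves, air, CH2Cl2, rt), a reaction type that accepts doubly ortho-substituted phenols at room temperature, should give 9.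

Step 2. The free phenol consumes borane and vinyl bromide is volatile, so the coupling may stay incomplete, or the alkylborane may undergo protodeboronation. The fallback sets out from 5 and comes back at 8. Hydroboration–oxidation (9-BBN, THF; then NaBO3·4H2O) would give 4-(3-hydroxypropyl)-2,6-dimethoxyphenol F3. An Appel reaction (I2, PPh3, imidazole, CH2Cl2), selective for the primary alcohol over the phenol, would give 4-(3-iodopropyl)-2,6-dimethoxyphenol F4. Copper-catalysed coupling with CH2=CHMgBr (3 equiv, the first deprotonating the phenol; CuI cat., THF, −30 to 0 °C) should give 8.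

Further compounds
F1 | step 4 | 8-{3-[2,6-dimethoxy-4-(4-oxobutyl)phenoxy]-5-methoxyphenyl}octanal | COc1cc(CCCCCCCC=O)cc(Oc2c(OC)cc(CCCC=O)cc2OC)c1
F2 | step 3 | [3-methoxy-5-(non-8-en-1-yl)phenyl]boronic acid | COc1cc(B(O)O)cc(CCCCCCCC=C)c1
F3 | step 2 | 4-(3-hydroxypropyl)-2,6-dimethoxyphenol | COc1cc(CCCO)cc(OC)c1O
F4 | step 2 | 4-(3-iodopropyl)-2,6-dimethoxyphenol | COc1cc(CCCI)cc(OC)c1O
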